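**Retrosynthetic overview**
- The target is the (7R,8S)-erythro 8-O-4′ neolignan. The C7 carbinol comes last, by chelation-controlled reduction of aryl ketone 13, with the allylic alcohol masked as a TBS ether until the final step.
- The strategy rests on ring A: a benzene ring with methoxy groups on the adjacent carbons C3 and C4 and its only carbon substituent (C7) on C1. C2–C3–C4–C5 with both oxygens is therefore 2,3-dimethoxybuta-1,3-diene 11, and C1/C6 are the alkyne carbons of ynone 10. The bonds C1–C2 and C5–C6 are made by (4+2) cycloaddition, followed by dehydrogenation.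
- Ynone 10 comes from Weinreb amide 7 and ethynylmagnesium bromide 8. The C8–O bond comes from Mitsunobu inversion of methyl (R)-lactate 5 by phenol 4, made from sinapic acid 1.
- Ring order: ring B is bought with sinapic acid; ring A is built in step 7 and aromatised in step 8.

Key step: step 7

Assumption: 2,3-dimethoxybuta-1,3-diene and ethynylmagnesium bromide (0.5 M in THF) are used as purchased. Atom numbers follow the neolignan convention (ring A = C1–C6, C7 = carbinol carbon, C8 = ether carbon).

**Step 1**
Reactants: 1 sinapic acid
Product: 2 methyl sinapate, methyl (E)-3-(4-hydroxy-3,5-dimethoxyphenyl)prop-2-enoate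
Conditions: MeOH, H2SO4 (cat.), reflux
Reagents that add atoms: methanol, CO
Why: Fischer esterification in excess methanol should drive the acid to the methyl ester, the phenol and the (E)-alkene being inert to catalytic acid.

**Step 2**
Reactants: 2 methyl sinapate
Product: 3 sinapyl alcohol, 4-[(E)-3-hydroxyprop-1-enyl]-2,6-dimethoxyphenol
Conditions: iBu2AlH (4 equiv), toluene/THF, –78 → 0 °C; aq. potassium sodium tartrate
Reagents that add atoms: none
Why: Ester reduction by an electrophilic aluminium hydride should give clean 1,2-reduction of the cinnamate to the (E)-allylic alcohol without touching the alkene, one extra equivalent being consumed by the phenol.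

**Step 3**
Reactants: 3 sinapyl alcohol
Product: 4 4-[(E)-3-(tert-butyldimethylsilyloxy)prop-1-enyl]-2,6-dimethoxyphenol
Conditions: TBSCl (1.05 equiv), imidazole, CH2Cl2/DMF, –10 → 0 °C
Reagents that add atoms: tert-butyldimethylsilyl chloride, CC(C)(C)[Si](C)(C)Cl
Why: Selective silylation: the unhindered primary allylic hydroxyl should react with TBSCl/imidazole faster than the phenol, which is flanked by two methoxy groups, so a slight excess at low temperature should give the mono-silyl ether.

**Step 4**
Reactants: 4 sinapyl alcohol mono-TBS ether (free phenol); 5 methyl (R)-lactate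
Product: 6 methyl (S)-2-[4-[(E)-3-(tert-butyldimethylsilyloxy)prop-1-enyl]-2,6-dimethoxyphenoxy]propanoate
Conditions: PPh3, DIAD, THF, 0 °C → rt
Reagents that add atoms: none
Why: Mitsunobu reaction: the phenoxide displaces the phosphonium-activated lactate oxygen by SN2 with inversion, turning the R carbinol carbon into the S aryloxy centre that becomes C8.

**Step 5**
Reactants: 6 methyl (S)-aryloxypropanoate
Product: 7 (S)-2-[4-[(E)-3-(tert-butyldimethylsilyloxy)prop-1-enyl]-2,6-dimethoxyphenoxy]-N-methoxy-N-methylpropanamide
Conditions: MeNH(OMe)·HCl, iPrMgCl, THF, –20 → –10 °C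
Reagents that add atoms: N,O-dimethylhydroxylamine hydrochloride, CNOC.Cl
Why: Weinreb amide formation by aminolysis of the ester with the chloromagnesium amide, which should attack the ester carbonyl at low temperature faster than it enolises it, so the C8 centre should be retained.

**Step 6**
Reactants: 7 Weinreb amide; 8 ethynylmagnesium bromide
Product: 10 (S)-4-[4-[(E)-3-(tert-butyldimethylsilyloxy)prop-1-enyl]-2,6-dimethoxyphenoxy]pent-1-yn-3-one, via bromomagnesium hemiaminal chelate 9 (not isolated)
Conditions: HC≡CMgBr (3 equiv), THF, 0 °C; inverse quench into cold 1 M aq. NaHSO4/Et2O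
Reagents that add atoms: none
Why: Weinreb ketone synthesis: the magnesium chelate 9 resists a second addition and collapses to the ynone only on quench, and pouring into cold acid protonates the released amine so that it cannot add to the ynone in conjugate fashion.

**Step 7**
Reactants: 10 ynone; 11 dimethoxybutadiene
Product: 12 (S)-2-[4-[(E)-3-(tert-butyldimethylsilyloxy)prop-1-enyl]-2,6-dimethoxyphenoxy]-1-(4,5-dimethoxycyclohexa-1,4-dien-1-yl)propan-1-one
Conditions: toluene, 2,6-di-tert-butyl-4-methylphenol (cat.), 90 °C, sealed tube, argon, diene in threefold excess; volatiles removed, crude used directly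
Reagents that add atoms: none
Why: The s-cis conformer of the electron-rich diene 11 and the electron-poor triple bond of ynone 10 should combine in a concerted, suprafacial, thermally allowed (4+2) cycloaddition of normal electron demand, the known Diels–Alder reaction of alkoxy-substituted butadienes with acetylenic ketones. Ring A closes as a six-membered carbocycle in one intermolecular event that forms C1–C2 and C5–C6 together and leaves a 1,4-cyclohexadiene. No stereocentre is created, since both new sp3 carbons are CH2 groups, and C8 lies outside the reacting π system and should not enolise in neutral toluene. The step needs chemoselectivity for the ynone over the (E)-styrenyl alkene, which electron demand provides because that alkene is unactivated and conjugated to an electron-rich arene. Regiochemistry does not arise because the diene is symmetric, so the two methoxy groups necessarily end up on C3 and C4. Excess diene and a radical inhibitor should hold back oligomerisation of the terminal ynone.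

**Step 8**
Reactants: 12 cyclohexadienyl ketone
Product: 13 (S)-2-[4-[(E)-3-(tert-butyldimethylsilyloxy)prop-1-enyl]-2,6-dimethoxyphenoxy]-1-(3,4-dimethoxyphenyl)propan-1-one
Conditions: DDQ (1.05 equiv), toluene, 0 °C; aq. NaHCO3 wash
Reagents that add atoms: none
Why: Dehydrogenative aromatisation of a 1,4-cyclohexadiene by hydride abstraction with DDQ: the ring C–H bonds of the bis-enol ether are far more hydridic than the allylic CH2OSi group, so one equivalent at 0 °C should be consumed by ring A only.

**Step 9**
Reactants: 13 aryl ketone
Product: 14 (1R,2S)-2-[4-[(E)-3-(tert-butyldimethylsilyloxy)prop-1-enyl]-2,6-dimethoxyphenoxy]-1-(3,4-dimethoxyphenyl)propan-1-ol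
Conditions: Zn(BH4)2 (stock solution in Et2O), Et2O, –20 → 0 °C; aq. NH4Cl
Reagents that add atoms: none
Why: Chelation-controlled (Cram chelate) hydride reduction: zinc holds the ketone oxygen and the C8 aryloxy oxygen in a five-membered ring and hydride attacks the carbonyl face anti to the C8 methyl group, which should set C7 as R (erythro to 8S).

**Step 10**
Reactants: 14 silyl-protected erythro alcohol
Product: 15 (1R,2S)-1-(3,4-dimethoxyphenyl)-2-[4-[(E)-3-hydroxyprop-1-enyl]-2,6-dimethoxyphenoxy]propan-1-ol (target, 7R,8S)
Conditions: Bu4NF, THF, 0 °C → rt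
Reagents that add atoms: none
Why: Fluoride-mediated desilylation driven by the strong Si–F bond should free the primary allylic alcohol without affecting the aryl ethers, the alkene geometry or either stereocentre.

**Compound list**
1 | sinapic acid | COc1cc(/C=C/C(=O)O)cc(OC)c1O | starting material
2 | methyl sinapate | COC(=O)/C=C/c1cc(OC)c(O)c(OC)c1 | intermediate
3 | sinapyl alcohol | OC/C=C/c1cc(OC)c(O)c(OC)c1 | intermediate
4 | 4-[(E)-3-(tert-butyldimethylsilyloxy)prop-1-enyl]-2,6-dimethoxyphenol | COc1cc(/C=C/CO[Si](C)(C)C(C)(C)C)cc(OC)c1O | intermediate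
5 | methyl (R)-lactate | COC(=O)[C@@H](C)O | starting material
6 | methyl (S)-2-[4-[(E)-3-(tert-butyldimethylsilyloxy)prop-1-enyl]-2,6-dimethoxyphenoxy]propanoate | COC(=O)[C@H](C)Oc1c(OC)cc(/C=C/CO[Si](C)(C)C(C)(C)C)cc1OC | intermediate
7 | (S)-2-[4-[(E)-3-(tert-butyldimethylsilyloxy)prop-1-enyl]-2,6-dimethoxyphenoxy]-N-methoxy-N-methylpropanamide | CON(C)C(=O)[C@H](C)Oc1c(OC)cc(/C=C/CO[Si](C)(C)C(C)(C)C)cc1OC | intermediate
8 | ethynylmagnesium bromide | C#C[Mg]Br | starting material
9 | bromomagnesium alkoxide of the tetrahedral adduct of 7 and 8 (both epimers at the hemiaminal carbon, 4S) | C#CC(O[Mg]Br)(N(C)OC)[C@H](C)Oc1c(OC)cc(/C=C/CO[Si](C)(C)C(C)(C)C)cc1OC | intermediate (not isolated)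
10 | (S)-4-[4-[(E)-3-(tert-butyldimethylsilyloxy)prop-1-enyl]-2,6-dimethoxyphenoxy]pent-1-yn-3-one | C#CC(=O)[C@H](C)Oc1c(OC)cc(/C=C/CO[Si](C)(C)C(C)(C)C)cc1OC | intermediate
11 | 2,3-dimethoxybuta-1,3-diene | C=C(OC)C(OC)=C | starting material
12 | (S)-2-[4-[(E)-3-(tert-butyldimethylsilyloxy)prop-1-enyl]-2,6-dimethoxyphenoxy]-1-(4,5-dimethoxycyclohexa-1,4-dien-1-yl)propan-1-one | COC1=C(OC)CC(C(=O)[C@H](C)Oc2c(OC)cc(/C=C/CO[Si](C)(C)C(C)(C)C)cc2OC)=CC1 | intermediate
13 | (S)-2-[4-[(E)-3-(tert-butyldimethylsilyloxy)prop-1-enyl]-2,6-dimethoxyphenoxy]-1-(3,4-dimethoxyphenyl)propan-1-one | COc1ccc(C(=O)[C@H](C)Oc2c(OC)cc(/C=C/CO[Si](C)(C)C(C)(C)C)cc2OC)cc1OC | intermediate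
14 | (1R,2S)-2-[4-[(E)-3-(tert-butyldimethylsilyloxy)prop-1-enyl]-2,6-dimethoxyphenoxy]-1-(3,4-dimethoxyphenyl)propan-1-ol | COc1ccc([C@@H](O)[C@H](C)Oc2c(OC)cc(/C=C/CO[Si](C)(C)C(C)(C)C)cc2OC)cc1OC | intermediate
15 | (1R,2S)-1-(3,4-dimethoxyphenyl)-2-[4-[(E)-3-hydroxyprop-1-enyl]-2,6-dimethoxyphenoxy]propan-1-ol | COc1ccc([C@@H](O)[C@H](C)Oc2c(OC)cc(/C=C/CO)cc2OC)cc1OC | target

**Totals**
Total step count: 10. Longest linear sequence: 10 steps, from sinapic acid 1.

**Steps most likely to fail**

Step 7. The cycloaddition may be slow enough that the terminal ynone oligomerises thermally, or the enol-ether diene and adduct may be lost to trace-acid hydrolysis. The fallback sets out from Weinreb amide 7: addition of commercial 3,4-dimethoxyphenylmagnesium bromide (THF, 0 °C) is a Weinreb ketone synthesis that should give aryl ketone 13 directly, so the route is rejoined at 13 and steps 6 to 8 are dropped. This buys ring A instead of building it and makes no new compound (F0).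

Step 6. The released N,O-dimethylhydroxylamine may add in conjugate fashion to the freshly liberated ynone during the quench, and C8 may epimerise if the mixture stays basic. The fallback sets out from Weinreb amide 7. Reduction with LiAlH4 (THF, –40 °C) should give (S)-2-[4-[(E)-3-(tert-butyldimethylsilyloxy)prop-1-enyl]-2,6-dimethoxyphenoxy]propanal F1, from which the amine is washed out before any ynone exists. Addition of ethynylmagnesium bromide 8 (THF, –78 °C) should give (4S)-4-[4-[(E)-3-(tert-butyldimethylsilyloxy)prop-1-enyl]-2,6-dimethoxyphenoxy]pent-1-yn-3-ol F2 as a mixture of carbinol epimers. Oxidation with Dess–Martin periodinane buffered by NaHCO3 in CH2Cl2 should return the route to ynone 10.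

Step 9. Facial selectivity may be poor if zinc chelation to the weakly basic aryloxy oxygen is incomplete, giving erythro/threo mixtures. The fallback sets out from ketone 13 and replaces substrate control by reagent control: borane reduction (BH3·SMe2, THF, –20 °C) catalysed by (R)-1-methyl-3,3-diphenyltetrahydro-1H,3H-pyrrolo[1,2-c][1,3,2]oxazaborole (Corey–Bakshi–Shibata reduction). With the aryl group as the large substituent this should deliver hydride to the face that gives 7R. The conditions are non-basic, so C8 should not epimerise, and the route is rejoined at 14. No new compound is made (F0).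

**Further compounds**
F0 | step 7 | none | none
F1 | step 6 | (S)-2-[4-[(E)-3-(tert-butyldimethylsilyloxy)prop-1-enyl]-2,6-dimethoxyphenoxy]propanal | O=C[C@H](C)Oc1c(OC)cc(/C=C/CO[Si](C)(C)C(C)(C)C)cc1OC
F2 | step 6 | (4S)-4-[4-[(E)-3-(tert-butyldimethylsilyloxy)prop-1-enyl]-2,6-dimethoxyphenoxy]pent-1-yn-3-ol (both C3 epimers) | C#CC(O)[C@H](C)Oc1c(OC)cc(/C=C/CO[Si](C)(C)C(C)(C)C)cc1OC
F0 | step 9 | none | none
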